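**Retrosynthetic overview**

1. Numbering used throughout: ring A = C1–C5 and C10; ring B = C5–C10; C17 = acid carbon on C8; C19 = acid carbon on C4; C20 = methyl on C10; C11–C12 = side-chain CH2 groups; C13–C16 = butenolide.
2. Enabling feature: in ring B, C8 is the α-carbon and C9 the β-carbon of the C17 carboxyl, C9 sits next to the fully substituted C10, and C7 is two carbons from C5. Ring B is therefore an acrylate unit (C9=C8–C17) inserted between a tertiary-radical site (C10) and a primary electrophile (C7), both carried by ring A.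
3. Butenolide last: C12–C13 by B-alkyl Suzuki coupling of a C9 vinyl group. The vinyl group comes from a C11 aldehyde, which also lets C8 and C9 settle all-equatorial.
4. Ring B: union of a ring-A tertiary oxalate (C10) bearing a 2-bromoethyl arm (C6–C7) with an (E)-enoate (C17–C8=C9–C11 acetal). C10–C9 forms by radical addition, then C7–C8 by enolate ring closure in the same flask.
5. Ring A: bought as a cyclohexenone acid. C4 is set by catalytic asymmetric conjugate methylation, C5 by a temporary cis-fused lactone (C19–O–C7) that later opens to the C19 ester and the C7 bromide. Ring order: A (purchased) → temporary lactone → B → butenolide.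

Key step: step 10

Assumption: 3-oxocyclohex-1-ene-1-carboxylic acid, 2,2-dimethoxyacetaldehyde (60% aqueous solution), tert-butyl 2-(diethoxyphosphoryl)acetate and 3-bromofuran-2(5H)-one are taken as purchasable.

**Route**

Step 1
Reactants: 1 3-oxocyclohex-1-ene-1-carboxylic acid; 2 2-bromoethanol
Product: 3 2-bromoethyl 3-oxocyclohex-1-ene-1-carboxylate
Conditions: DCC, DMAP (cat.), CH2Cl2, 0 °C → rt
Reagents that add atoms: none
Why: Steglich esterification of the vinylogous keto acid with the primary alcohol places the future C6–C7 unit on the C19 carboxyl as a tether; no stereocentre is formed.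

Step 2
Reactants: 3 2-bromoethyl 3-oxocyclohex-1-ene-1-carboxylate
Product: 5 2-bromoethyl (1S)-1-methyl-3-[(trimethylsilyl)oxy]cyclohex-2-ene-1-carboxylate, via methylzinc enolate 4 (not isolated)
Conditions: Me2Zn, Cu(OTf)2 (2.5 mol %), chiral sulfonate-bearing NHC ligand (as its imidazolinium salt, 2.5 mol %), toluene, −30 °C; then TMSOTf, −30 → 0 °C
Reagents that add atoms: dimethylzinc C[Zn]C; trimethylsilyl triflate C[Si](C)(C)OS(=O)(=O)C(F)(F)F
Why: Copper-catalysed asymmetric conjugate addition of dimethylzinc to a cyclic γ-keto enoate (the ester-bearing carbon is β to the ketone) forms the C4 quaternary centre on the face chosen by the chiral NHC–copper catalyst (ligand enantiomer selected for 1S), and O-silylation of the zinc enolate fixes the enolate regiochemistry at C10=C5.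

Step 3
Reactants: 5 2-bromoethyl (1S)-1-methyl-3-[(trimethylsilyl)oxy]cyclohex-2-ene-1-carboxylate
Product: 7 (4aS,8aS)-8a-methylhexahydro-1H-isochromene-1,5(6H)-dione (cis-fused keto δ-lactone), via tetrabutylammonium enolate 6 (not isolated)
Conditions: TBAT (Bu4N Ph3SiF2), THF (0.01 M), 4 Å MS, rt → 45 °C
Reagents that add atoms: tetrabutylammonium difluorotriphenylsilicate CCCC[N+](CCCC)(CCCC)CCCC.F[Si-](F)(c1ccccc1)(c1ccccc1)c1ccccc1 (cation in 6 only)
Why: Fluoride unmasks the enolate, which closes the δ-lactone by intramolecular C-alkylation (6-exo-tet SN2 on the primary bromide, run dilute because the ester tether must reach its s-cis form); the tether hangs from C19 and can reach only the enolate face on its own side, so C5 is set with C6 cis to C19 (cis ring fusion).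

Step 4
Reactants: 7 (4aS,8aS)-8a-methylhexahydro-1H-isochromene-1,5(6H)-dione
Product: 8 (4aR,8aS)-8a-methyl-5-methylideneoctahydro-1H-isochromen-1-one
Conditions: Zn, CH2Br2, TiCl4, THF/CH2Cl2, 0 °C → rt
Reagents that add atoms: dibromomethane BrCBr
Why: Takai–Lombardo methylenation converts the hindered, enolisable ketone into the exocyclic alkene under non-basic conditions, so the C5 centre next to the carbonyl is not epimerised and the lactone is untouched.

Step 5
Reactants: 8 (4aR,8aS)-8a-methyl-5-methylideneoctahydro-1H-isochromen-1-one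
Product: 10 4-methoxybenzyl (1S,2R)-2-(2-hydroxyethyl)-1-methyl-3-methylidenecyclohexane-1-carboxylate, via cesium hydroxy carboxylate 9 (not isolated)
Conditions: CsOH·H2O, THF/H2O, 0 °C → rt; evaporate; then PMBCl, DMF, rt
Reagents that add atoms: cesium hydroxide [Cs+].[OH-]; 4-methoxybenzyl chloride COc1ccc(CCl)cc1
Why: Saponification of the lactone followed by SN2 O-alkylation of the hindered carboxylate (esterification by alkylation, independent of acyl attack) frees the C7 hydroxyl and protects C19 as an acid-labile ester without touching a stereocentre.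

Step 6
Reactants: 10 4-methoxybenzyl (1S,2R)-2-(2-hydroxyethyl)-1-methyl-3-methylidenecyclohexane-1-carboxylate
Product: 11 4-methoxybenzyl (1S,2R)-2-(2-bromoethyl)-1-methyl-3-methylidenecyclohexane-1-carboxylate
Conditions: CBr4, PPh3, CH2Cl2, 0 °C
Reagents that add atoms: tetrabromomethane BrC(Br)(Br)Br
Why: The Appel reaction turns the primary alcohol into the primary bromide that will serve as the C7 electrophile; the hindered ester and the alkene are inert.

Step 7
Reactants: 11 4-methoxybenzyl (1S,2R)-2-(2-bromoethyl)-1-methyl-3-methylidenecyclohexane-1-carboxylate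
Product: 12 4-methoxybenzyl (1S,2S,3S)-2-(2-bromoethyl)-3-hydroxy-1,3-dimethylcyclohexane-1-carboxylate
Conditions: Co(acac)2 (20 mol %), PhSiH3, O2 (1 atm), THF, rt
Reagents that add atoms: dioxygen O=O
Why: Mukaiyama hydration (cobalt-hydride hydrogen-atom transfer to the 1,1-disubstituted alkene, then oxygen capture of the tertiary radical) gives the Markovnikov tertiary alcohol and creates the C20 methyl; the new C10 centre, drawn as the epimer expected from capture anti to the C5 arm and the C19 ester, is of no consequence because it becomes a planar radical in step 10.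

Step 8
Reactants: 12 4-methoxybenzyl (1S,2S,3S)-2-(2-bromoethyl)-3-hydroxy-1,3-dimethylcyclohexane-1-carboxylate
Product: 14 cesium 2-{[(1S,2S,3S)-2-(2-bromoethyl)-3-{[(4-methoxybenzyl)oxy]carbonyl}-1,3-dimethylcyclohexyl]oxy}-2-oxoacetate, via methyl oxalate 13 (not isolated)
Conditions: ClCOCO2Me, Et3N, DMAP (cat.), CH2Cl2, 0 °C → rt; then 1 M aq. CsOH (1.0 equiv), THF, rt
Reagents that add atoms: methyl chlorooxoacetate COC(=O)C(=O)Cl; cesium hydroxide [Cs+].[OH-]
Why: Acylation of the tertiary alcohol with methyl chlorooxoacetate and selective hydrolysis of the far more electrophilic oxalate methyl ester with one equivalent of CsOH give the cesium oxalate, the established photoredox precursor of tertiary radicals.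

Step 9
Reactants: 15 2,2-dimethoxyacetaldehyde; 16 tert-butyl 2-(diethoxyphosphoryl)acetate
Product: 17 tert-butyl (2E)-4,4-dimethoxybut-2-enoate
Conditions: K2CO3, H2O/THF, rt
Reagents that add atoms: none
Why: Horner–Wadsworth–Emmons olefination of the glyoxal mono-acetal with the stabilised phosphonate gives the (E)-enoate, the C8–C9 unit carrying C17 as ester and C11 as masked aldehyde.

Step 10
Reactants: 14 cesium oxalate of the ring-A tertiary alcohol; 17 tert-butyl (2E)-4,4-dimethoxybut-2-enoate
Product: 19 6-tert-butyl 1-(4-methoxybenzyl) (1S,4aS,5S,6R,8aR)-5-(dimethoxymethyl)-1,4a-dimethyldecahydronaphthalene-1,6-dicarboxylate (drawn as the expected major C8/C9 isomer), via cesium ester enolate 18 (not isolated)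
Conditions: Ir[dF(CF3)ppy]2(dtbbpy)PF6 (2 mol %), 17 (3 equiv), dry DMF/DME (1:3), 4 Å MS, blue LEDs (450 nm), 40 °C
Reagents that add atoms: none
Why: Proposed new method: The photoexcited trivalent iridium complex oxidises the oxalate of 14, loss of two CO2 gives the tertiary C10 radical, this adds to C9 of 17 (Giese addition), the resulting C8 α-ester radical is reduced by the divalent iridium to the cesium enolate 18 (radical–polar crossover), and 18 closes ring B by SN2 attack of C8 on the C7 bromide. The closest known reaction types are the photoredox Giese coupling of tertiary-alcohol oxalates with enoates and the photoredox radical addition–polar cyclisation cascades of haloalkyl-substituted acceptors; what is new is that the leaving group sits on the radical partner and that a cyclohexane is closed. Ring B closes in the 6-exo-tet mode through a chair in which the C5 and C10 arms are trans-diequatorial on ring A and the ester and the acetal carbon are equatorial. C10 is set by the substrate, since the acceptor can reach the planar radical only on the α face, anti to the C5 arm and away from the syn-axial C19 ester, which gives the trans ring fusion; C9 is set in the same addition (hydrogen anti to C20, the acetal carbon over the unhindered C1 side) and C8 in the chair alkylation, and both can be corrected by equilibration in step 11. The step needs addition at C9 and not at C8, secured by the single activating ester, and C-alkylation faster than protonation or acyl attack, secured by the dry aprotic medium, the primary bromide and the fact that C8 and the C19 ester lie on opposite faces of ring A.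

Step 11
Reactants: 19 decalin acetal diester
Product: 20 6-tert-butyl 1-(4-methoxybenzyl) (1S,4aS,5S,6R,8aR)-5-formyl-1,4a-dimethyldecahydronaphthalene-1,6-dicarboxylate
Conditions: 1 M aq. HCl, THF, rt; then KOtBu (0.2 equiv), t-BuOH/THF, 0 °C → rt
Reagents that add atoms: water O
Why: Acid hydrolysis of the dimethyl acetal (both esters survive dilute aqueous acid) gives the C11 aldehyde, and catalytic alkoxide then equilibrates C9 through the aldehyde enolate and C8 through the ester enolate to the all-equatorial 8α-ester/9β-formyl arrangement, the thermodynamic minimum because an axial group at C8 would be syn-axial to C20.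

Step 12
Reactants: 20 decalin aldehyde diester
Product: 21 6-tert-butyl 1-(4-methoxybenzyl) (1S,4aR,5S,6R,8aR)-5-ethenyl-1,4a-dimethyldecahydronaphthalene-1,6-dicarboxylate
Conditions: Ph3PCH3Br, KOtBu, THF, 0 °C → rt
Reagents that add atoms: methyltriphenylphosphonium bromide C[P+](c1ccccc1)(c1ccccc1)c1ccccc1.[Br-]
Why: Wittig methylenation of the hindered aldehyde gives the C9 vinyl group (C11=C12); the basic ylide cannot move C9 away from its already thermodynamic configuration.

Step 13
Reactants: 21 vinyl decalin diester; 22 3-bromofuran-2(5H)-one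
Product: 24 6-tert-butyl 1-(4-methoxybenzyl) (1S,4aR,5S,6R,8aR)-1,4a-dimethyl-5-[2-(2-oxo-2,5-dihydrofuran-3-yl)ethyl]decahydronaphthalene-1,6-dicarboxylate, via B-alkyl-9-BBN 23 (not isolated)
Conditions: 9-BBN, THF, 0 °C → rt; then 22, PdCl2(dppf) (5 mol %), AsPh3 (10 mol %), 3 M aq. K3PO4, DMF, rt
Reagents that add atoms: 9-borabicyclo[3.3.1]nonane [BH]1C2CCCC1CCC2 (boron in 23 only)
Why: Anti-Markovnikov hydroboration of the monosubstituted alkene with 9-BBN followed by B-alkyl Suzuki–Miyaura coupling with the α-bromobutenolide forms the C12–C13 bond and delivers the α-substituted butenolide at the right oxidation level, with no stereocentre involved.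

Step 14
Reactants: 24 butenolide diester
Product: 25 (1S,4aR,5S,6R,8aR)-1,4a-dimethyl-5-[2-(2-oxo-2,5-dihydrofuran-3-yl)ethyl]decahydronaphthalene-1,6-dicarboxylic acid (CNP0478950.1)
Conditions: TFA, anisole, CH2Cl2, 0 °C → rt
Reagents that add atoms: none
Why: Acidolysis cleaves both esters by alkyl–oxygen fission (tert-butyl cation to isobutene, 4-methoxybenzyl cation trapped by anisole), conditions under which the butenolide and all stereocentres are stable, to give the diacid.

**Compound list**

1 | 3-oxocyclohex-1-ene-1-carboxylic acid | O=C1CCCC(C(=O)O)=C1 | starting material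
2 | 2-bromoethanol | OCCBr | starting material
3 | 2-bromoethyl 3-oxocyclohex-1-ene-1-carboxylate | O=C1CCCC(C(=O)OCCBr)=C1 | intermediate
4 | methylzinc enolate (O–Zn on C10, C10=C5) of 2-bromoethyl (1S)-1-methyl-3-oxocyclohexane-1-carboxylate | C[Zn]OC1=C[C@@](C)(C(=O)OCCBr)CCC1 | intermediate
5 | 2-bromoethyl (1S)-1-methyl-3-[(trimethylsilyl)oxy]cyclohex-2-ene-1-carboxylate | C[Si](C)(C)OC1=C[C@@](C)(C(=O)OCCBr)CCC1 | intermediate
6 | tetrabutylammonium enolate corresponding to 5 | [O-]C1=C[C@@](C)(C(=O)OCCBr)CCC1.CCCC[N+](CCCC)(CCCC)CCCC | intermediate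
7 | (4aS,8aS)-8a-methylhexahydro-1H-isochromene-1,5(6H)-dione, cis-fused | O=C1CCC[C@]2(C)C(=O)OCC[C@H]12 | intermediate
8 | (4aR,8aS)-8a-methyl-5-methylideneoctahydro-1H-isochromen-1-one, cis-fused | C=C1CCC[C@]2(C)C(=O)OCC[C@H]12 | intermediate
9 | cesium (1S,2R)-2-(2-hydroxyethyl)-1-methyl-3-methylidenecyclohexane-1-carboxylate | C=C1CCC[C@](C)(C(=O)[O-])[C@@H]1CCO.[Cs+] | intermediate
10 | 4-methoxybenzyl (1S,2R)-2-(2-hydroxyethyl)-1-methyl-3-methylidenecyclohexane-1-carboxylate | C=C1CCC[C@](C)(C(=O)OCc2ccc(OC)cc2)[C@@H]1CCO | intermediate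
11 | 4-methoxybenzyl (1S,2R)-2-(2-bromoethyl)-1-methyl-3-methylidenecyclohexane-1-carboxylate | C=C1CCC[C@](C)(C(=O)OCc2ccc(OC)cc2)[C@@H]1CCBr | intermediate
12 | 4-methoxybenzyl (1S,2S,3S)-2-(2-bromoethyl)-3-hydroxy-1,3-dimethylcyclohexane-1-carboxylate | C[C@]1(O)CCC[C@](C)(C(=O)OCc2ccc(OC)cc2)[C@@H]1CCBr | intermediate
13 | 4-methoxybenzyl (1S,2S,3S)-2-(2-bromoethyl)-3-[(methoxyoxalyl)oxy]-1,3-dimethylcyclohexane-1-carboxylate | C[C@]1(OC(=O)C(=O)OC)CCC[C@](C)(C(=O)OCc2ccc(OC)cc2)[C@@H]1CCBr | intermediate
14 | cesium 2-{[(1S,2S,3S)-2-(2-bromoethyl)-3-{[(4-methoxybenzyl)oxy]carbonyl}-1,3-dimethylcyclohexyl]oxy}-2-oxoacetate | C[C@]1(OC(=O)C(=O)[O-])CCC[C@](C)(C(=O)OCc2ccc(OC)cc2)[C@@H]1CCBr.[Cs+] | intermediate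
15 | 2,2-dimethoxyacetaldehyde | COC(OC)C=O | starting material
16 | tert-butyl 2-(diethoxyphosphoryl)acetate | CCOP(=O)(OCC)CC(=O)OC(C)(C)C | starting material
17 | tert-butyl (2E)-4,4-dimethoxybut-2-enoate | COC(OC)/C=C/C(=O)OC(C)(C)C | intermediate
18 | cesium tert-butyl ester enolate (at C8) of the open-chain C10–C9 adduct, C4, C5, C9 and C10 configured as in 19 | C[C@]1([C@H](C=C([O-])OC(C)(C)C)C(OC)OC)CCC[C@](C)(C(=O)OCc2ccc(OC)cc2)[C@@H]1CCBr.[Cs+] | intermediate
19 | 6-tert-butyl 1-(4-methoxybenzyl) (1S,4aS,5S,6R,8aR)-5-(dimethoxymethyl)-1,4a-dimethyldecahydronaphthalene-1,6-dicarboxylate | C[C@]12CCC[C@](C)(C(=O)OCc3ccc(OC)cc3)[C@@H]1CC[C@@H](C(=O)OC(C)(C)C)[C@@H]2C(OC)OC | intermediate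
20 | 6-tert-butyl 1-(4-methoxybenzyl) (1S,4aS,5S,6R,8aR)-5-formyl-1,4a-dimethyldecahydronaphthalene-1,6-dicarboxylate | C[C@]12CCC[C@](C)(C(=O)OCc3ccc(OC)cc3)[C@@H]1CC[C@@H](C(=O)OC(C)(C)C)[C@@H]2C=O | intermediate
21 | 6-tert-butyl 1-(4-methoxybenzyl) (1S,4aR,5S,6R,8aR)-5-ethenyl-1,4a-dimethyldecahydronaphthalene-1,6-dicarboxylate | C[C@]12CCC[C@](C)(C(=O)OCc3ccc(OC)cc3)[C@@H]1CC[C@@H](C(=O)OC(C)(C)C)[C@@H]2C=C | intermediate
22 | 3-bromofuran-2(5H)-one | O=C1OCC=C1Br | starting material
23 | 6-tert-butyl 1-(4-methoxybenzyl) (1S,4aR,5S,6R,8aR)-5-[2-(9-borabicyclo[3.3.1]nonan-9-yl)ethyl]-1,4a-dimethyldecahydronaphthalene-1,6-dicarboxylate | C[C@]12CCC[C@](C)(C(=O)OCc3ccc(OC)cc3)[C@@H]1CC[C@@H](C(=O)OC(C)(C)C)[C@@H]2CCB1C2CCCC1CCC2 | intermediate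
24 | 6-tert-butyl 1-(4-methoxybenzyl) (1S,4aR,5S,6R,8aR)-1,4a-dimethyl-5-[2-(2-oxo-2,5-dihydrofuran-3-yl)ethyl]decahydronaphthalene-1,6-dicarboxylate | C[C@]12CCC[C@](C)(C(=O)OCc3ccc(OC)cc3)[C@@H]1CC[C@@H](C(=O)OC(C)(C)C)[C@@H]2CCC1=CCOC1=O | intermediate
25 | (1S,4aR,5S,6R,8aR)-1,4a-dimethyl-5-[2-(2-oxo-2,5-dihydrofuran-3-yl)ethyl]decahydronaphthalene-1,6-dicarboxylic acid | C[C@]12CCC[C@](C)(C(=O)O)[C@@H]1CC[C@@H](C(=O)O)[C@@H]2CCC1=CCOC1=O | target

**Step count and risks**

Total step count: 14. Longest linear sequence: 13 (steps 1–8 and 10–14; step 9 is a one-step branch).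

Steps most likely to fail:

1. Step 10 (proposed new method). What may go wrong: protonation of the enolate, or its Michael addition to a second molecule of acceptor, before it alkylates C7; and poor facial selectivity of the radical addition at C10. Fallback with known chemistry, setting out from 11 and returning at 19: hydrogen-atom-transfer olefin coupling of the 1,1-disubstituted alkene of 11 with 17 (Fe(acac)3, PhSiH3, EtOH/ethylene glycol, 60 °C) forms the C10–C9 bond and, after protonation, gives the open-chain bromo diester F1. A separate ester-enolate alkylation (KN(SiMe3)2, THF, −78 → 0 °C) then closes ring B to 19. This stepwise path also bypasses steps 7 and 8.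

2. Step 3. What may go wrong: slow ring closure because the ester tether must rotate into its s-cis form, so that intermolecular alkylation, proton exchange with the product and loss of HBr from the bromoethyl ester compete. Fallback, setting out from 1 and returning at 10, with the arm delivered intermolecularly: alkylation of 1 with PMBCl/K2CO3 gives 4-methoxybenzyl 3-oxocyclohex-1-ene-1-carboxylate F2. The conjugate methylation and silylation of step 2 give 4-methoxybenzyl (1S)-1-methyl-3-[(trimethylsilyl)oxy]cyclohex-2-ene-1-carboxylate F3. TBAT and 2-[(tert-butyldimethylsilyl)oxy]ethyl triflate alkylate C5 to the keto ester F4; both C5 epimers are expected, so the ketone is equilibrated with DBU, the required isomer separated and the other recycled. Takai–Lombardo methylenation gives the silyl ether alkene F5, and Bu4NF removes the silyl group to give 10.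

3. Step 13. What may go wrong: base-induced decomposition of the bromobutenolide, and protodeboronation or β-hydride elimination outpacing transmetalation. Fallback, setting out from 21 and returning at 24, building the butenolide by enolate alkylation and sulfoxide elimination: hydroboration as in step 13 to 23 and oxidative work-up (NaBO3) give the primary alcohol F6. I2/PPh3/imidazole gives the primary iodide F7. The lithium enolate of 3-(phenylsulfanyl)dihydrofuran-2(3H)-one (LiN(i-Pr)2, THF/DMPU, −78 → 0 °C) is alkylated by F7 to the sulfide lactone F8. mCPBA (−78 °C) gives the sulfoxide F9, whose thermal syn-elimination toward the ring CH2 (toluene, 110 °C) gives 24.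

Further compounds
F1 | step 10 | 4-methoxybenzyl 2-(2-bromoethyl)-3-(4-tert-butoxy-1,1-dimethoxy-4-oxobutan-2-yl)-1,3-dimethylcyclohexane-1-carboxylate, C4, C5, C9 and C10 configured as in 19 | C[C@]1([C@H](CC(=O)OC(C)(C)C)C(OC)OC)CCC[C@](C)(C(=O)OCc2ccc(OC)cc2)[C@@H]1CCBr
F2 | step 3 | 4-methoxybenzyl 3-oxocyclohex-1-ene-1-carboxylate | O=C1CCCC(C(=O)OCc2ccc(OC)cc2)=C1
F3 | step 3 | 4-methoxybenzyl (1S)-1-methyl-3-[(trimethylsilyl)oxy]cyclohex-2-ene-1-carboxylate | C[Si](C)(C)OC1=C[C@@](C)(C(=O)OCc2ccc(OC)cc2)CCC1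
F4 | step 3 | 4-methoxybenzyl (1S,2S)-2-{2-[(tert-butyldimethylsilyl)oxy]ethyl}-1-methyl-3-oxocyclohexane-1-carboxylate | O=C1CCC[C@](C)(C(=O)OCc2ccc(OC)cc2)[C@@H]1CCO[Si](C)(C)C(C)(C)C
F5 | step 3 | 4-methoxybenzyl (1S,2R)-2-{2-[(tert-butyldimethylsilyl)oxy]ethyl}-1-methyl-3-methylidenecyclohexane-1-carboxylate | C=C1CCC[C@](C)(C(=O)OCc2ccc(OC)cc2)[C@@H]1CCO[Si](C)(C)C(C)(C)C
F6 | step 13 | 6-tert-butyl 1-(4-methoxybenzyl) (1S,4aR,5S,6R,8aR)-5-(2-hydroxyethyl)-1,4a-dimethyldecahydronaphthalene-1,6-dicarboxylate | C[C@]12CCC[C@](C)(C(=O)OCc3ccc(OC)cc3)[C@@H]1CC[C@@H](C(=O)OC(C)(C)C)[C@@H]2CCO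
F7 | step 13 | 6-tert-butyl 1-(4-methoxybenzyl) (1S,4aR,5S,6R,8aR)-5-(2-iodoethyl)-1,4a-dimethyldecahydronaphthalene-1,6-dicarboxylate | C[C@]12CCC[C@](C)(C(=O)OCc3ccc(OC)cc3)[C@@H]1CC[C@@H](C(=O)OC(C)(C)C)[C@@H]2CCI
F8 | step 13 | 6-tert-butyl 1-(4-methoxybenzyl) (1S,4aR,5S,6R,8aR)-1,4a-dimethyl-5-{2-[2-oxo-3-(phenylsulfanyl)oxolan-3-yl]ethyl}decahydronaphthalene-1,6-dicarboxylate, both epimers at the lactone α-carbon | C[C@]12CCC[C@](C)(C(=O)OCc3ccc(OC)cc3)[C@@H]1CC[C@@H](C(=O)OC(C)(C)C)[C@@H]2CCC1(Sc4ccccc4)CCOC1=O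
F9 | step 13 | 6-tert-butyl 1-(4-methoxybenzyl) (1S,4aR,5S,6R,8aR)-1,4a-dimethyl-5-{2-[2-oxo-3-(phenylsulfinyl)oxolan-3-yl]ethyl}decahydronaphthalene-1,6-dicarboxylate | C[C@]12CCC[C@](C)(C(=O)OCc3ccc(OC)cc3)[C@@H]1CC[C@@H](C(=O)OC(C)(C)C)[C@@H]2CCC1(S(=O)c4ccccc4)CCOC1=O
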